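**Assumption:** Agrimol C has no stereocentres, and the SMILES carries no stereodescriptors. There is therefore no enantiomer to set, and every intermediate is achiral.

## Retrosynthetic overview
1. Remove the two aryl C‑CH3 groups last. Each terminal ring then has a single aromatic C–H (C5, flanked by OH and OMe), and the central ring has none. The C5–H is converted to CH3 by Mannich aminomethylation then hydrogenolysis, which avoids building the hard‑to‑make "OMe next to Me" terminal unit.
2. Cut both Ar–CH2–Ar bonds. Each terminal acylphloroglucinol is alkylated at its most nucleophilic carbon (C3, between two OH groups), through the o‑quinone methide of its Mannich base, on the central 2,4,6‑trihydroxybutyrophenone.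
3. Both acylarenes come from one BF3‑mediated C‑butyrylation each, of phloroglucinol and of 3,5‑dihydroxyanisole.
4. No ring is constructed. All three arenes come from commercial phenols. Bond‑forming order: acyl C–C, then the two CH2 bridges, then the two CH3 groups.

## Route

**Step 1**
Reactants: 1 (phloroglucinol), 2 (butyric acid)
Product: 3 (2,4,6‑trihydroxybutyrophenone)
Conditions: BF3·OEt2 (neat, 5 equiv), 90 °C, 3 h
Reagents that add atoms: none
Why: BF3‑mediated Friedel–Crafts C‑acylation of phloroglucinol stops at the mono‑ketone because the acyl group deactivates the ring; no stereocentre is formed.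

**Step 2**
Reactants: 4 (3,5‑dihydroxyanisole), 2 (butyric acid, 1.0 equiv)
Product: 5 (1‑(2,4‑dihydroxy‑6‑methoxyphenyl)butan‑1‑one)
Conditions: BF3·OEt2, 80 °C, 2 h; chromatographic removal of the 2,6‑dihydroxy‑4‑methoxy isomer
Reagents that add atoms: none
Why: Friedel–Crafts acylation goes to the carbon para to one OH and ortho to the other OH and the OMe, which is the most electron‑rich site, giving the acyl group flanked by OH and OMe as in the target.

**Step 3**
Reactants: 5
Product: 8 (1‑[3‑(dimethylaminomethyl)‑2,4‑dihydroxy‑6‑methoxyphenyl]butan‑1‑one)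
Conditions: 40% aq. Me2NH (1.1 equiv), 37% aq. CH2O (1.1 equiv), EtOH, 0 → 25 °C, 12 h
Reagents that add atoms: 6 dimethylamine (CNC); 7 formaldehyde (C=O)
Why: Mannich ortho‑aminomethylation occurs at C3, the carbon between the two OH groups, which is the most nucleophilic site and gives the best intramolecular N···H–O stabilisation of the product.

**Step 4**
Reactants: 8 (2.3 equiv), 3 (1.0 equiv)
Product: 9 (tris‑aryl skeleton: central butyrylphloroglucinol bearing two 2,4‑dihydroxy‑6‑methoxy‑3‑butyrylbenzyl arms; terminal C5–H still free)
Conditions: MeCN, 80 °C, sealed tube, 16 h (Me2NH lost)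
Reagents that add atoms: none (the CH2 comes from 8)
Why: Thermal loss of Me2NH gives an o‑quinone methide that is trapped twice by the more nucleophilic central ring at its two equivalent C3/C5 positions (Friedel–Crafts‑type hydroxybenzylation); the acyl group on the central ring blocks over‑alkylation.

**Step 5**
Reactants: 9
Product: 10 (bis‑Mannich base: a CH2NMe2 group at C5 of each terminal ring)
Conditions: 40% aq. Me2NH (6 equiv), 37% aq. CH2O (4 equiv), EtOH–THF (1:1), 25 → 45 °C, 24 h
Reagents that add atoms: 6 dimethylamine (CNC); 7 formaldehyde (C=O)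
Why: The only aromatic C–H in the molecule are the two terminal‑ring C5–H, each activated by ortho OH, ortho OMe and para OH, so double Mannich aminomethylation is regiochemically unambiguous.

**Step 6**
Reactants: 10
Product: 11 (Agrimol C)
Conditions: H2 (1 atm), 10% Pd/C, EtOH, 25 °C, 8 h
Reagents that add atoms: none (H2 adds only hydrogen)
Why: Hydrogenolysis of the o‑hydroxybenzylic C–N bonds converts each ArCH2NMe2 into ArCH3, with loss of Me2NH. The chelated aryl ketones, OMe groups and diarylmethane CH2 bridges survive these mild conditions, and no stereocentre is involved.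

## Compound list
1 | phloroglucinol | Oc1cc(O)cc(O)c1 | starting material
2 | butyric acid | CCCC(=O)O | starting material
3 | 2,4,6‑trihydroxybutyrophenone | CCCC(=O)c1c(O)cc(O)cc1O | intermediate
4 | 3,5‑dihydroxyanisole | COc1cc(O)cc(O)c1 | starting material
5 | 1‑(2,4‑dihydroxy‑6‑methoxyphenyl)butan‑1‑one | CCCC(=O)c1c(O)cc(O)cc1OC | intermediate
6 | dimethylamine | CNC | starting material
7 | formaldehyde | C=O | starting material
8 | 1‑[3‑(dimethylaminomethyl)‑2,4‑dihydroxy‑6‑methoxyphenyl]butan‑1‑one | CCCC(=O)c1c(O)c(CN(C)C)c(O)cc1OC | intermediate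
9 | tris‑aryl skeleton (terminal C5–H free) | CCCC(=O)c1c(O)c(Cc2c(O)c(C(=O)CCC)c(OC)cc2O)c(O)c(Cc2c(O)c(C(=O)CCC)c(OC)cc2O)c1O | intermediate
10 | bis‑Mannich base of 9 | CCCC(=O)c1c(O)c(Cc2c(O)c(C(=O)CCC)c(OC)c(CN(C)C)c2O)c(O)c(Cc2c(O)c(C(=O)CCC)c(OC)c(CN(C)C)c2O)c1O | intermediate
11 | Agrimol C (achiral) | CCCC(=O)c1c(O)c(Cc2c(O)c(C)c(OC)c(C(=O)CCC)c2O)c(O)c(Cc2c(O)c(C)c(OC)c(C(=O)CCC)c2O)c1O | target

## Totals
Total steps: 6. Longest linear sequence: 5 (4 → 5 → 8 → 9 → 10 → 11, i.e. steps 2–6).

## Three steps most likely to fail
1. **Step 2 (regioselective butyrylation of 3,5‑dihydroxyanisole).** Acylation may give the 2,6‑dihydroxy‑4‑methoxy isomer or diacylation.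
   Fallback: make 5 from 3 instead. Benzylate the para OH (BnBr, K2CO3), mono‑O‑methylate one of the two equivalent chelated ortho OH groups (MeI, K2CO3, DMF), then remove the benzyl ether by hydrogenolysis (H2, Pd/C).
2. **Step 4 (double o‑QM heterocoupling).** The Mannich base 8 may homodimerise through its own C5, or stop at the mono‑adduct.
   Fallback: reverse the polarity. Convert 3 to its 3,5‑bis(dimethylaminomethyl) Mannich base and heat it with about 2.3 equiv of 5 as the nucleophile, accepting a C3/C5 isomer separation on the terminal rings.
3. **Steps 5–6 (late‑stage double reductive C‑methylation).** Possible problems are incomplete bis‑aminomethylation, oligomerisation through o‑QMs, or over‑reduction of a ketone during hydrogenolysis.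
   Fallback: replace the Mannich/hydrogenolysis pair with direct C‑methylation of 9 (MeI, 2.2 equiv, NaOMe/MeOH, 0 °C), tolerating the gem‑dimethyl and O‑methyl by‑products and separating them.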